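At 5.00 min the alder run shows 3.3% of target and the larch run 1.4%, with the same substrate and temperature but 30 mM of reagent against 20 mM.

| flask | substrate | reagent | temperature | remark | time |
|---|---|---|---|---|---|
| alder | 20 mM | 30 mM | 5 °C | the very flask that is asked about, followed so far |  |
| larch | 20 mM | 20 mM | 5 °C | run made earlier |  |
| flask | 20 mM | 30.0 mM | 5 °C |  | 80 min |

| run | time / min | target / % |
|---|---|---|
| alder | 5.00 | 3.3 |
| alder | 8.00 | 8.4 |
| alder | 12.0 | 12.1 |
| alder | 20.0 | 19.0 |
| alder | 30.0 | 19.9 |
| alder | 40.0 | 19.8 |
| alder | 60.0 | 20.8 |
| larch | 0.333 | 0 |
| larch | 1.00 | 0.3 |
| larch | 1.50 | 0 |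
| larch | 2.50 | 0.5 |
| larch | 4.00 | 1.8 |
| larch | 5.00 | 1.4 |
| larch | 6.00 | 3.1 |

(readings scatter by 0.5 percentage points)

- what is taken out of target is counted as made
- the earlier runs do not show what temperature does; that part of a forecast is a guess
- additions bring no volume worth counting

- summer: at 80 min raise the temperature by 15 K, then wait 2.5 h
- autumn: at 80 min take out 90% of the target then present, then wait 2.5 h
- dawn: at 80 min add reagent, 100% of the amount charged, then wait 2.5 h
- winter: change nothing and wait 2.5 h more

- target, in percent of the substrate first charged, at 80 min
- the option that brings most further target ("none" if no option brings more than 2 percentage points) (summer / autumn / dawn / winter / none)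
- target present, with what was taken out counted in, in percent of the substrate first charged, after summer
- target present, with what was taken out counted in, in percent of the substrate first charged, after dawn

Compare the two readings by asking to what power of c_reagent the early rate answers:

n = ln(target in alder / target in larch) / ln(c_reagent in alder / c_reagent in larch) = 2.11

This is a rough reading, since the scatter of 0.5 percentage points is large on a reading as small as the larch one. Still, the nearest whole number is two, and both runs start with a lag. So I take it that reagent is used twice on the way to target, and I count two reagent per substrate carried through. That gives a limit for alder: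

c_reagent / (two × c_substrate) = 75.0%

I call this the reagent ceiling: the share of the substrate that the reagent charge can carry to the end. For larch it is 50.0%. Both stand below the whole substrate charge , so by my count reagent is the limiting reagent in both.

The two runs end differently on the page. Larch was last read at 6.00 min, at 3.1%, with no flat stretch shown, so its end is unread. Alder goes flat after 20.0 min, and its last three readings average 20.2%. A rate that follows the square of c_reagent falls sharply as reagent is used, so I read this sudden stop as a lack of reagent. That plateau reading stands 55 points below the ceiling, so if a lack of reagent is what stopped alder, the reagent went into forms the readings do not show.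

My own reckoning is therefore 20.2% at 80 min, nothing from waiting, and more target from added reagent. What heat does, the runs don't show.

The forecast gave 20.4%, chose dawn, and put summer at 21.5% and dawn at 35%, with the ground: “Fresh reagent helps under either reading”.

The alder flask gives 19.9%, and the best option is summer, reaching 37.1% against 32.3% for dawn, while winter brings 0 points.

    target ⇌ isomer of the product (K = 2.10, k = 0.00260 /s, Ea = 78.0 kJ/mol, ΔH = −52.0 kJ/mol)
    intermediate C ⇌ intermediate D (K = 0.560, k = 0.00210 /s, Ea = 74.0 kJ/mol, ΔH = −23.0 kJ/mol)
    reagent + intermediate B → intermediate C (k = 0.160 /M/s, Ea = 46.0 kJ/mol)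
    substrate ⇌ intermediate A (K = 0.940, k = 0.00270 /s, Ea = 78.0 kJ/mol, ΔH = −30.0 kJ/mol)
    reagent + intermediate A → intermediate B (k = 0.610 /M/s, Ea = 59.0 kJ/mol)
    reagent + intermediate B ⇌ intermediate E (K = 4.00 /M, k = 0.00350 /M/s, Ea = 70.0 kJ/mol, ΔH = −65.0 kJ/mol)
    reagent + intermediate B → intermediate D (k = 0.0180 /M/s, Ea = 58.0 kJ/mol)
    intermediate C → target (k = 0.00350 /s, Ea = 89.0 kJ/mol)
    (constants at 5 °C)

At 80.0 min the alder flask has 0.0497% of its reagent left, with the ceiling of 75.0% unfilled: it holds 19.9% target, 41.7% isomer of the product and 26.4% intermediate B. The neighbouring flask with 120 mM of reagent has a ceiling of 300%, more than the whole substrate, so the same count expects substrate to run out first, with 66.7% of the reagent remaining. That flask ends with 0% substrate, 66.7% of its reagent and 32.3% target.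

(The data are calculated from invented constants, and the scatter is random.)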